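**Retrosynthetic overview**
- The target is a depside of two 2,4-dihydroxy-6-(2-oxononyl)benzoate units (ring A = acyl half, ring B = methyl ester half). No ring is formed in the route; both benzene rings are bought as orsellinate units.
- Last disconnection: three phenolic acetates (protecting groups only).
- Key disconnection: both ArCH2–C(=O)C7H15 bonds at once, giving the bis(benzylic bromide) of the acetylated depside plus two equivalents of the unmasked octanoyl anion donor (C5H5)2Zr(Cl)C(O)C7H15 (from 1-heptene, (C5H5)2Zr(H)Cl and CO), joined under palladium catalysis.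
- The bis-bromide comes from twofold radical bromination of per-acetylated methyl lecanorate.
- The depside ester comes from di-O-acetylorsellinoyl chloride and the 4-OH of methyl orsellinate.

Assumption: the target has no stereocentre and is achiral, so there is no enantiomer to control; the route delivers the single compound drawn.

**Route**

Step 1
Reactants: 1 orsellinic acid (2,4-dihydroxy-6-methylbenzoic acid)
Product: 2 2,4-diacetoxy-6-methylbenzoic acid
Conditions: Ac2O (2.5 equiv), pyridine, 0 °C to rt; cold dilute HCl work-up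
Reagents that add atoms: acetic anhydride, CC(=O)OC(C)=O
Why: Phenol O-acetylation (as in the aspirin synthesis) caps both hydroxyls, which prevents self-condensation of the later acid chloride and makes ring A electron-poor enough for the radical bromination; no stereocentre is formed.

Step 2
Reactants: 2 2,4-diacetoxy-6-methylbenzoic acid; 3 methyl orsellinate (methyl 2,4-dihydroxy-6-methylbenzoate)
Product: 6 methyl 2-acetoxy-4-[(2,4-diacetoxy-6-methylbenzoyl)oxy]-6-methylbenzoate, via acid chloride 4 (not isolated), via 2-hydroxy depside 5 (not isolated)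
Conditions: (COCl)2, DMF (cat.), CH2Cl2, 0 °C to rt, evaporate; 3, Et3N, CH2Cl2, 0 °C to rt; then Ac2O, DMAP (cat.), rt
Reagents that add atoms: acetic anhydride, CC(=O)OC(C)=O
Why: Acid chloride esterification (the classical depside coupling of an acyl-protected orsellinoyl chloride) goes to the 4-OH of 3 because the 2-OH is hydrogen-bonded to the ester carbonyl and less acidic, and DMAP-catalysed acetylation then caps that 2-OH in the same pot; no stereocentre is formed.

Step 3
Reactants: 6 methyl 2-acetoxy-4-[(2,4-diacetoxy-6-methylbenzoyl)oxy]-6-methylbenzoate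
Product: 7 methyl 2-acetoxy-6-(bromomethyl)-4-{[2,4-diacetoxy-6-(bromomethyl)benzoyl]oxy}benzoate
Conditions: NBS (2.1 equiv), AIBN (10 mol %), PhCF3, 85 °C
Reagents that add atoms: N-bromosuccinimide, O=C1CCC(=O)N1Br
Why: Twofold Wohl–Ziegler radical bromination of the two ring methyl groups, with the acyloxy and ester substituents suppressing ionic ring bromination as they do for acetoxytoluenes and methyl o-toluate; no stereocentre is formed.

Step 4
Reactants: 8 1-heptene
Product: 10 chloro(octanoyl)bis(cyclopentadienyl)zirconium, via heptylzirconocene chloride 9 (not isolated)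
Conditions: (C5H5)2Zr(H)Cl, CH2Cl2, rt, 1 h; then CO (1 atm), rt, 2 h; concentrate under argon
Reagents that add atoms: chlorohydridobis(cyclopentadienyl)zirconium, [H][Zr](Cl)(C1C=CC=C1)C1C=CC=C1; carbon monoxide, [C-]#[O+]
Why: Anti-Markovnikov hydrozirconation of the terminal alkene followed by migratory insertion of CO into the Zr–C bond gives the stable acylzirconocene chloride, an unmasked octanoyl anion donor; no stereocentre is formed.

Step 5
Reactants: 7 methyl 2-acetoxy-6-(bromomethyl)-4-{[2,4-diacetoxy-6-(bromomethyl)benzoyl]oxy}benzoate; 10 chloro(octanoyl)bis(cyclopentadienyl)zirconium (2.6 equiv)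
Product: 11 methyl 2-acetoxy-4-{[2,4-diacetoxy-6-(2-oxononyl)benzoyl]oxy}-6-(2-oxononyl)benzoate
Conditions: PdCl2(PPh3)2 (10 mol %), toluene, rt to 40 °C; pH 7 buffer work-up
Reagents that add atoms: none
Why: Palladium-catalysed cross-coupling of an acylzirconocene chloride with a benzylic bromide (oxidative addition of ArCH2–Br to zerovalent palladium, acyl transfer from zirconium, reductive elimination) joins the electrophilic benzylic carbon to the normally electrophilic acyl carbon at both arms, under neutral conditions that leave the depside ester, the methyl ester and the acetates untouched; no stereocentre is formed.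

Step 6
Reactants: 11 methyl 2-acetoxy-4-{[2,4-diacetoxy-6-(2-oxononyl)benzoyl]oxy}-6-(2-oxononyl)benzoate
Product: 12 methyl 4-{[2,4-dihydroxy-6-(2-oxononyl)benzoyl]oxy}-2-hydroxy-6-(2-oxononyl)benzoate (target, CNP0110390.0)
Conditions: NH4OAc (10 equiv), MeOH–H2O (4:1), rt
Reagents that add atoms: none
Why: Neutral ammonium-acetate-mediated transesterification removes the three phenolic acetates, while the doubly ortho-substituted depside and methyl benzoate carbonyls are sterically shielded and the near-neutral pH avoids the ketone enolate that would close an isocoumarin and expel ring B; no stereocentre is formed.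

**Compound list**
1 | orsellinic acid (2,4-dihydroxy-6-methylbenzoic acid) | Cc1cc(O)cc(O)c1C(=O)O | starting material
2 | 2,4-diacetoxy-6-methylbenzoic acid | Cc1cc(OC(C)=O)cc(OC(C)=O)c1C(=O)O | intermediate
3 | methyl orsellinate (methyl 2,4-dihydroxy-6-methylbenzoate) | COC(=O)c1c(C)cc(O)cc1O | starting material
4 | 2,4-diacetoxy-6-methylbenzoyl chloride | Cc1cc(OC(C)=O)cc(OC(C)=O)c1C(Cl)=O | intermediate
5 | methyl 4-[(2,4-diacetoxy-6-methylbenzoyl)oxy]-2-hydroxy-6-methylbenzoate | COC(=O)c1c(C)cc(OC(=O)c2c(C)cc(OC(C)=O)cc2OC(C)=O)cc1O | intermediate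
6 | methyl 2-acetoxy-4-[(2,4-diacetoxy-6-methylbenzoyl)oxy]-6-methylbenzoate | COC(=O)c1c(C)cc(OC(=O)c2c(C)cc(OC(C)=O)cc2OC(C)=O)cc1OC(C)=O | intermediate
7 | methyl 2-acetoxy-6-(bromomethyl)-4-{[2,4-diacetoxy-6-(bromomethyl)benzoyl]oxy}benzoate | COC(=O)c1c(CBr)cc(OC(=O)c2c(CBr)cc(OC(C)=O)cc2OC(C)=O)cc1OC(C)=O | intermediate
8 | 1-heptene | C=CCCCCC | starting material
9 | chloro(heptyl)bis(cyclopentadienyl)zirconium (cyclopentadienyl rings drawn sigma-bonded) | CCCCCCC[Zr](Cl)(C1C=CC=C1)C1C=CC=C1 | intermediate
10 | chloro(octanoyl)bis(cyclopentadienyl)zirconium (cyclopentadienyl rings drawn sigma-bonded) | CCCCCCCC(=O)[Zr](Cl)(C1C=CC=C1)C1C=CC=C1 | intermediate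
11 | methyl 2-acetoxy-4-{[2,4-diacetoxy-6-(2-oxononyl)benzoyl]oxy}-6-(2-oxononyl)benzoate | COC(=O)c1c(CC(=O)CCCCCCC)cc(OC(=O)c2c(CC(=O)CCCCCCC)cc(OC(C)=O)cc2OC(C)=O)cc1OC(C)=O | intermediate
12 | methyl 4-{[2,4-dihydroxy-6-(2-oxononyl)benzoyl]oxy}-2-hydroxy-6-(2-oxononyl)benzoate | CCCCCCCC(=O)Cc1cc(OC(=O)c2c(O)cc(O)cc2CC(=O)CCCCCCC)cc(O)c1C(=O)OC | target

**Count and risks**
Total step count: 6. Longest linear sequence: 5 (steps 1, 2, 3, 5, 6); step 4 prepares the acyl donor in parallel.

The three steps most likely to fail: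

1. Step 3, the twofold benzylic bromination. Two similar methyl groups must each take exactly one bromine, so under- and over-brominated material will lower the yield of 7. The fallback sets out from 6 and deliberately over-brominates with NBS (4.4 equiv, AIBN, PhCF3, 85 °C) to the single product methyl 2-acetoxy-6-(dibromomethyl)-4-{[2,4-diacetoxy-6-(dibromomethyl)benzoyl]oxy}benzoate F1. One bromine per arm is then removed by halophilic reduction with diethyl phosphite and iPr2NEt in THF at 0 °C, which comes back to the route at 7.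

2. Step 5, the twofold acyl anion coupling. Decarbonylation of the acylpalladium species, bibenzyl homocoupling or a sluggish second coupling next to the ortho esters could erode the yield. The fallback sets out from 7 and inverts the polarity at the benzylic carbons instead: zinc insertion (Zn dust, LiCl, THF, rt) gives methyl 2-acetoxy-6-[(bromozincio)methyl]-4-({2,4-diacetoxy-6-[(bromozincio)methyl]benzoyl}oxy)benzoate F2. Acylation of F2 with octanoyl chloride (2.4 equiv) under Pd(PPh3)4 (5 mol %) in THF at rt comes back to the route at 11.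

3. Step 6, the global deacetylation. The product carries a ketone two atoms away from an aryl ester, and any enolisation can close an isocoumarin and cleave the depside. The fallback sets out from 11 and masks both ketones first (HC(OMe)3, PPTS, MeOH, rt) as methyl 2-acetoxy-4-{[2,4-diacetoxy-6-(2,2-dimethoxynonyl)benzoyl]oxy}-6-(2,2-dimethoxynonyl)benzoate F3. With no enolisable ketone left, the acetates are removed with K2CO3 (cat.) in MeOH at 0 °C to give methyl 4-{[2,4-dihydroxy-6-(2,2-dimethoxynonyl)benzoyl]oxy}-2-hydroxy-6-(2,2-dimethoxynonyl)benzoate F4. The ketals are then hydrolysed with AcOH–THF–H2O at rt, which comes back to the route at 12.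

**Further compounds**
F1 | step 3 | methyl 2-acetoxy-6-(dibromomethyl)-4-{[2,4-diacetoxy-6-(dibromomethyl)benzoyl]oxy}benzoate | COC(=O)c1c(C(Br)Br)cc(OC(=O)c2c(C(Br)Br)cc(OC(C)=O)cc2OC(C)=O)cc1OC(C)=O
F2 | step 5 | methyl 2-acetoxy-6-[(bromozincio)methyl]-4-({2,4-diacetoxy-6-[(bromozincio)methyl]benzoyl}oxy)benzoate | COC(=O)c1c(C[Zn]Br)cc(OC(=O)c2c(C[Zn]Br)cc(OC(C)=O)cc2OC(C)=O)cc1OC(C)=O
F3 | step 6 | methyl 2-acetoxy-4-{[2,4-diacetoxy-6-(2,2-dimethoxynonyl)benzoyl]oxy}-6-(2,2-dimethoxynonyl)benzoate | COC(=O)c1c(CC(OC)(OC)CCCCCCC)cc(OC(=O)c2c(CC(OC)(OC)CCCCCCC)cc(OC(C)=O)cc2OC(C)=O)cc1OC(C)=O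
F4 | step 6 | methyl 4-{[2,4-dihydroxy-6-(2,2-dimethoxynonyl)benzoyl]oxy}-2-hydroxy-6-(2,2-dimethoxynonyl)benzoate | COC(=O)c1c(CC(OC)(OC)CCCCCCC)cc(OC(=O)c2c(CC(OC)(OC)CCCCCCC)cc(O)cc2O)cc1O
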